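Solid D feeds a solution of Z.

the same everywhere: D 0.25 M; Z 1.00 equiv; time 12 min

| run | temperature |
|---|---|
| grey | 150 °C |
| green | 110 °C |
| red | 130 °C |

    L + Z → J + E (k1 = 0.0052 M⁻¹ s⁻¹, Ea1 = 82.0 kJ mol⁻¹)
    Z + Q → G + E (k2 = 0.014 M⁻¹ s⁻¹, Ea2 = 76.0 kJ mol⁻¹)
    J ⇌ X (K3 = 0.33, k3 = 2.7 × 10⁻⁴ s⁻¹, Ea3 = 112 kJ mol⁻¹, ΔH3 = −17.0 kJ mol⁻¹)
    Z + J → G + E (k4 = 0.0024 M⁻¹ s⁻¹, Ea4 = 90.0 kJ mol⁻¹)
    D ⇌ L, rate k5*(cs5 - [L]) while solid is left; crystals form when [L] > cs5 (cs5 = 19 mM, k5 = 8.3 × 10⁻⁴ s⁻¹)
    L + Z → Q + E (k6 = 0.0024 M⁻¹ s⁻¹, Ea6 = 78.0 kJ mol⁻¹)
    (constants at 110 °C)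

- D is a solid; its amount is given per volume of the solution
- the list of constants is for 110 °C, to be carried to other temperatures by the activation energies and enthalpies
- at the start none of D is in solution
- what has only dissolved of D counts as not reacted

- the best flask by share of J in all that became J or G or X; "all alike" if 1.5 percentage points covers them all (grey / green / red / all alike)
- share of J in all that became J or G or X, grey
- share of J in all that became J or G or X, green
- share of J in all that became J or G or X, red

A molecule of D, once dissolved as L, meets two forks, and the reckoning here follows it through them. With kd the dissolution coefficient and cs the solubility, L arrives at no more than kd·cs per unit time. Even at two Z per molecule, the run can therefore consume at most 0.0227 M of Z, less than the 0.25 M charged, so [Z] is taken as constant and each step with Z as pseudo-first-order.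

At the first fork, L becomes J with chance φ = kJ/(kJ + kQ), where kJ and kQ are the constants of L + Z → J + E and L + Z → Q + E; Q is counted as G already. At the second fork, J meets Z with constant kG, that of Z + J → G + E. L comes up toward its steady level with a time constant τ, the reciprocal of kd + (kJ + kQ)[Z], so J is reckoned as fed evenly over t − τ, t being the time of the run, and the share of J follows from N:

N = kG[Z](t − τ)

share of J = φ(1 − e^(−N))/N

grey: φ = 0.709, τ = 0.767 min, N = 5.84, share 12.1%

green: φ = 0.684, τ = 6.11 min, N = 0.212, share 61.6%

red: φ = 0.698, τ = 2.22 min, N = 1.43, share 37.1%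

N is the number of J lifetimes against Z that the run offers once L has come up. From green to grey it grows 27.5-fold while φ barely shifts, so the reckoning names green as best.

One number leaves two things out in green. J goes to X with constant 2.7 × 10⁻⁴ s⁻¹, about half of kG[Z], which lowers the share. Q lives 4.76 min against Z, so some of it is still short of G at the end, which raises the share.

The forecast named green best, with 13% for grey, 64% for green and 35% for red, holding that “Heat speeds the onward loss of J to G and the Q route to G”.

The simulation gives 12.9% for grey, 64.6% for green and 34.9% for red, with green best, and green stands above its reckoned share.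

The neighbour of green takes 1.70 equiv of Z, so [Z] is 0.425 M, and φ, which holds no [Z], stays at 0.684. There τ is 4.11 min, shorter than in green, and N is 0.483, larger than the 0.212 of green. The same line gives a share of 54.2%. The simulated neighbour gives 54.4%, with 98% of its charged Z still unbound at the end.

(The constants used here stand for no real mixture, and the outcome is calculated.)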